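## Analysis of the target

Dysidenone A (31) joins a trans-fused decalin (ring A: C10–C1–C2–C3=C4–C5; ring B: C5–C6–C7–C8–C9–C10) through the C11 methylene on C8 to a cyclopentenone head (C1′ carbinol with OH and CO2Me, C2′H=C3′(OMe), C4′=O, C5′H–C11). Calling the face that carries the C5 methyl α, ring B holds four contiguous stereocentres: C5 (quaternary, methyl α), C10 (H β, hence trans fusion), C9 (methyl α and axial, syn-diaxial to the C5 methyl) and C8 (quaternary, methyl β-axial, C11 α-equatorial). The head adds C1′ and C5′, with C11 cis to the ester and trans to the hydroxyl; C5′ is α to the ketone and epimerisable, and both centres are too far from the decalin to be steered by it. The C3=C4 alkene beside quaternary C5 is acid-sensitive (protonation invites hydride and methyl shifts), and the β-hydroxy ketone/α-hydroxy ester is open to retro-aldol cleavage in strong base. The hard parts are two quaternary carbons placed 1,4 across ring B, each next to another stereocentre, a C9 methyl in the less stable axial position, and a highly oxidised five-membered ring with no direct assembly. The strategy rests on ring B: its methyls on C5 and C8 are para to each other with C6 and C9 between them, which is the pattern of 2,5-dimethyl-1,4-benzoquinone when C6 and C9 are read as the carbonyl carbons, and C4/C5 bear vicinal methyls so that a C4-methylated diene can bond to the methyl-bearing quinone carbon. The head maps onto a 2-hydroxy-5-methoxy-3-alkyl-1,4-benzoquinone by loss of one ring carbon to the ester, so an electron-rich arene can stand in for it until late.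

## Retrosynthetic reasoning

**Head group, 31 back to 27.** The C1′ carbinol carbon and its ester carbon are read as the two adjacent carbonyl carbons of a cyclic 1,2-dione, so the five-membered ring is re-expanded to hydroxyquinone 27. The cut is made here because a quaternary α-hydroxy ester on a ring is the signature of a benzilic acid contraction, and a quinone can be carried as an arene. The trione tautomer of 27 would enolise back to 27 through its C3–H, so the forward sequence first oxidises that carbon (28), contracts (29), esterifies (30) and then removes the extra hydroxyl reductively (31).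

**Quinone back to arene, 27 to 25.** No C–C bond is cut: 27 comes from dimethoxyquinone 26 by selective hydrolysis and 26 from tetramethoxyarene 25 by oxidative demethylation. This gains an inert aromatic ring that survives organolithium and dissolving-metal steps.

**C11–aryl bond, 25 to 21 + 22.** C11 is neopentylic, so displacement at C11 is not realistic. The bond is therefore cut so that C11 is an aldehyde carbon (21) and the arene is the nucleophile (23 from symmetrical 22); the benzylic oxygen of 24 is then removed.

**C3=C4 alkene, 21 back to 15.** The alkene is traced to the C3 ketone 15 through enol triflate 18. It is installed late because it would not survive the hydrogenations and the epoxidising oxidant that ring B needs. The forward sequence must place the double bond toward C4 and not C2, which is why it passes through the equilibrated enol ether 16.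

**C8–methyl bond and C6 oxygen, 15 back to 11.** The quaternary C8 is cut at its methyl group: conjugate addition of methyl to enone 11 enters axially and fixes C8. The resulting enolate 12 is also the handle, as triflate 13, for removing the C6 oxygen (14).

**C11–O bond, 11 back to 8.** The oxygen on C11 is traced to a C–H bond of the C8 methyl of enone 8, reached through its vinylogous enol ether 9. This turns the methyl that came with the quinone into the future linker carbon, so that the methyl added later can take the axial site.

**C9 methyl, 8 back to 5.** The C9 methyl is cut back to the C9 carbonyl by way of the methylene compound 6 and its hydrogenation to 7. This distinguishes the two quinone-derived carbonyls by their steric environment and sets C9 by addition of hydrogen away from the C5 methyl.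

**C10, 5 back to 4.** The trans ring fusion is traced to the cis adduct by epimerisation next to the C9 ketone.

**Ring A, 4 back to 2 + 3.** The C4–C5 and C1–C10 bonds are cut in a [4+2] sense. This is the only disconnection that removes ring A, the C5 quaternary centre and the C4 methyl together and leaves two small achiral partners.

**Diene, 2 back to 1.** The silyl enol ether is cut at O–Si, leading to the enone 1.

## Alternatives that were turned down

Alternative 1: The cyclopentenone is disconnected at C1′–C2′, leading to the cross-conjugated dienone A1 with a 1-methoxyvinyl arm and an ester-bearing enone arm. In the forward direction A1 would undergo a Cu(OTf)2/bis(oxazoline)-catalysed 4π-electrocyclisation to the cyclopentenone ester A2, followed by hydroxylation at C1′. In its favour, the head group is built convergently and its stereocentres come under catalyst and substrate control (the oxidant would enter C1′ anti to C11), which is stronger than the chosen route, where C1′ is not controlled. Against it, A1 places the acceptor at the bond-forming terminus, not the usual polarisation, so cyclisation should be slow. The oxyallyl cation can also lose the acidic C1′–H to give the C1′=C5′ enone and erase both centres. The decalin with its four stereocentres must still be made separately. The chosen strategy gives instead the whole decalin core with absolute control from two commercial partners, at the price of a head group that needs separation.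

Alternative 2: Both carbocycles are disconnected at once (C1–C2 and C5–C10), leading to the achiral acyclic trienone A3. In the forward direction A3 would undergo an oxazaborolidinium-catalysed intramolecular Diels–Alder reaction to the trans-decalone A4. In its favour, rings A and B, the C3=C4 alkene and the C4/C5 methyls arrive together, so ring A needs none of the five redox steps that the chosen route spends on C3; on that point it is clearly better. Against it, A4 has a gem-dimethyl C8, so one of two nearly equivalent methyls would have to be oxidised selectively to become C11, and no step controls that. The C9 ketone is then flanked by a quaternary carbon, which makes the axial C9 methyl hard to install. The diene terminus C5 carries an inward methyl that disfavours the s-cis conformer. The chosen route differentiates C8 from the start, because the quinone methyl becomes C11 and the incoming methyl is forced axial.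

Alternative 3: The C9–methyl bond is disconnected intramolecularly, leading to the (bromomethyl)dimethylsilyl ether A5 of a C11 alcohol with a C9=C10 alkene. In the forward direction Bu3SnH would trigger a 6-exo radical cyclisation and hydrogen transfer to the siloxane A6, followed by protodesilylation. In its favour, the tether delivers the C9 carbon cis to C11 and the hydrogen atom sets C10, a firmer control of C9 than the face-selective hydrogenation used here. Against it, this is a stereo-relay on a finished bicycle: the C8 quaternary centre, the alkene and the enantiopure decalin must already exist, ring A still lacks its methyl and alkene, and three operations plus a difficult C–Si protonolysis are spent on one methyl group. The chosen strategy forms a ring and three stereocentres in the step that also sets the absolute configuration.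

Key step: step 2

Assumption 1: the catalyst from (S)-diphenylprolinol is taken to expose the quinone face that leads to 4 as drawn; if the facial sense is the reverse, the (R)-catalyst is used and nothing else changes.
Assumption 2: C4 of 4–15 is written as set in the cycloaddition; any epimerisation there in steps 6 or 11 is harmless because C4 becomes trigonal in step 12.
Assumption 3: C1′ and C5′ are formed without useful bias from the remote decalin, so steps 21–23 are expected to give diastereomers that are separated at the end.

## Route

Step 1
Reactants: 1 pent-1-en-3-one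
Product: 2 (Z)-3-(triisopropylsilyloxy)penta-1,3-diene
Conditions: i-Pr3SiOTf, Et3N, Et2O, 0 °C → rt
Reagents that add atoms: triisopropylsilyl triflate, CC(C)[Si](OS(=O)(=O)C(F)(F)F)(C(C)C)C(C)C
Why: Soft enolisation (silyl triflate activates the carbonyl, the amine removes a proton from the only enolisable carbon) gives the 2-silyloxy diene; the methyl should settle cis to oxygen, the (Z)-geometry that can reach the s-cis diene conformer with the methyl pointing outward.

Step 2
Reactants: 2 (Z)-3-(triisopropylsilyloxy)penta-1,3-diene, 3 2,5-dimethyl-1,4-benzoquinone
Product: 4 cis-fused adduct (ring A: C2=C3 silyl enol ether, 4β-Me; 5α-Me, 10α-H; ring B: 6,9-dione, C7=C8 with 8-Me)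
Conditions: (S)-B-(o-tolyl)diphenylprolinol oxazaborolidine (20 mol %), HNTf2 (18 mol %), CH2Cl2, −78 °C
Reagents that add atoms: none
Why: The N-protonated oxazaborolidine is a chiral boron Lewis acid that binds the C9 carbonyl through the lone pair on the C10–H side, which lowers the LUMO of the C5=C10 bond and makes the methyl-bearing C5 its electrophilic end. The diene then adds in a concerted but asynchronous suprafacial [4+2] cycloaddition in which its nucleophilic terminus C4 (the β-carbon of the enol ether) bonds to C5 ahead of the C1–C10 bond; the closest known reaction type is the oxazaborolidinium-catalysed enantioselective Diels–Alder reaction of substituted 1,4-benzoquinones with 2-silyloxy dienes. Ring A is the only ring closed and it is closed by the cycloaddition itself, its two new σ bonds C4–C5 and C1–C10 forming on one face of a quinone double bond and leaving the enol ether at C2=C3. C5 is set by the catalyst, whose aryl group covers one face of the bound enone; C10 follows from suprafacial addition (H cis to the C5 methyl); C4 follows from the endo transition state and the (Z)-geometry of 2, which place the C4 methyl trans to the C5 methyl. The step needs regioselectivity (C4 to C5), which is secured by the match of the silyloxy-polarised diene with the catalyst-polarised enone. It needs no site selectivity, because 3 has an inversion centre and both double bonds give the same adduct. A second addition is not expected because the remaining C7=C8 bond of 4 is a crowded trisubstituted ene-dione and no longer a quinone.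

Step 3
Reactants: 4 cis-fused adduct
Product: 5 trans-fused ene-dione (as 4 but 10β-H)
Conditions: DBU (0.3 equiv), PhMe, rt
Reagents that add atoms: none
Why: Reversible removal of the C10 proton α to the C9 carbonyl (C5 is quaternary, so no aromatisation) and reprotonation anti to the adjacent C5 methyl; the trans isomer should be favoured kinetically and thermodynamically because only it lets the C4 and C5 methyls sit trans-diaxial without the syn-axial C4-methyl/C9 contact or the eclipsing with the C3 silyloxy group found in the two cis conformers (base-mediated epimerisation).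

Step 4
Reactants: 5 trans-fused ene-dione
Product: 6 9-methylene dienone (C6 ketone, C7=C8, C9=CH2; ring A unchanged)
Conditions: Cp2Ti(μ-Cl)(μ-CH2)AlMe2 (1.1 equiv), pyridine, THF/PhMe, −40 → 0 °C
Reagents that add atoms: Cp2Ti(μ-Cl)(μ-CH2)AlMe2, C[Al-]1(C)C[Ti](C2C=CC=C2)(C2C=CC=C2)[Cl+]1
Why: Titanium methylidene olefination ([2+2] then cycloreversion) is non-basic, so C10 keeps its configuration; the C6 carbonyl is screened on its α face by the C5 methyl and on its β face by the axial C4 methyl, so the bulky carbene should take the C9 carbonyl.

Step 5
Reactants: 6 9-methylene dienone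
Product: 7 9α-methyl enone (C6 ketone, C7=C8 with 8-Me, 9β-H)
Conditions: H2 (1 atm), RhCl(PPh3)3 (10 mol %), PhH, rt
Reagents that add atoms: none
Why: Homogeneous hydrogenation picks the 1,1-disubstituted exocyclic alkene over the trisubstituted enone and enol ether bonds; rhodium delivers hydrogen to the β face of C9 because the α face is covered by the 1,3-related axial C5 methyl, so C9–H ends β and the new methyl α-axial.

Step 6
Reactants: 7 9α-methyl enone
Product: 8 C3 dioxolane enone (ring A saturated, 3,3-ethylenedioxy)
Conditions: HO(CH2)2OH, TsOH·H2O (5 mol %), CH2Cl2, rt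
Reagents that add atoms: ethylene glycol, OCCO
Why: Protonation of the enol ether at C2 gives the C3 oxocarbenium ion, which the diol captures twice with loss of the silanol (acetal exchange of an enol ether); the hindered conjugated C6 ketone does not ketalise, and C3 is now masked against the base and oxidant of step 7.

Step 7
Reactants: 8 C3 dioxolane enone
Product: 10 11-hydroxy enone (C8–CH2OH), via trimethylsilyl dienol ether 9 (not isolated)
Conditions: LiN(i-Pr)2, Me3SiCl, THF, −78 °C; then DMDO, acetone/CH2Cl2, −78 → −20 °C; pH 4 citrate work-up
Reagents that add atoms: dimethyldioxirane, CC1(C)OO1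
Why: With no hydrogen on C5 the amide removes a γ-proton, and it should take one from the C8 methyl because the equatorial C9–H lies near the enone plane and cannot overlap with the π system, which also protects the C9 configuration; the exocyclic C8=C11 bond of the 1-silyloxy diene is epoxidised and the epoxide collapses to the enone with oxygen on C11 (vinylogous Rubottom oxidation).

Step 8
Reactants: 10 11-hydroxy enone
Product: 11 11-triisopropylsilyloxy enone
Conditions: i-Pr3SiCl, imidazole, DMF, rt
Reagents that add atoms: chlorotriisopropylsilane, CC(C)[Si](Cl)(C(C)C)C(C)C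
Why: Silylation of the primary allylic alcohol; a silyl ether is a poor leaving group, so the cuprate will not expel the γ-oxygen, and this group survives the ketal hydrolysis of step 11.

Step 9
Reactants: 11 11-triisopropylsilyloxy enone
Product: 13 C6 enol triflate (C6(OTf)=C7; 8β-Me, 8α-CH2OSi), via lithium enolate 12 (not isolated)
Conditions: Me2CuLi (from CuI, MeLi), Et2O, −30 → 0 °C; then PhNTf2, THF/DMPU, 0 °C → rt
Reagents that add atoms: lithium dimethylcuprate, [Li+].C[Cu-]C; N-phenylbis(trifluoromethanesulfonimide), O=S(=O)(N(c1ccccc1)S(=O)(=O)C(F)(F)F)C(F)(F)F
Why: Cuprate conjugate addition to the β,β-disubstituted enone goes through a chair-like enolate, that is axially at C8 from the β face, which is also anti to the axial C9 methyl, so C8 becomes quaternary with the new methyl β-axial and C11 α-equatorial; the regiodefined enolate is trapped on oxygen as the triflate.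

Step 10
Reactants: 13 C6 enol triflate
Product: 14 saturated ketal silyl ether (C6 and C7 now CH2)
Conditions: H2 (1 atm), PtO2, NaHCO3, EtOAc, rt
Reagents that add atoms: none
Why: Hydrogenolysis of the vinyl C–O bond and saturation of C6=C7 over platinum remove the C6 oxygen in one operation (ketone deoxygenation through the enol triflate); the bicarbonate takes up the triflic acid, so the dioxolane and silyl ether stay, and no stereocentre is formed.

Step 11
Reactants: 14 saturated ketal silyl ether
Product: 15 C3 ketone
Conditions: PPTS, acetone/H2O (10:1), 60 °C
Reagents that add atoms: water, O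
Why: Acid-catalysed acetal hydrolysis, helped by relief of the 1,3-diaxial contact between the axial dioxolane oxygen and the C5 methyl; the neopentylic triisopropylsilyl ether tolerates the weak acid.

Step 12
Reactants: 15 C3 ketone
Product: 16 C3=C4 trimethylsilyl enol ether
Conditions: Me3SiCl, NaI, Et3N, MeCN, 40 °C
Reagents that add atoms: chlorotrimethylsilane, C[Si](C)(C)Cl
Why: Enol silylation with in-situ iodotrimethylsilane and amine is reversible (the ammonium iodide reprotonates the enol ethers), so the mixture should settle on the more substituted C3=C4 isomer, which also frees the axial C4 methyl from its syn-axial contacts (thermodynamic silyl enol ether formation); C4 stops being a stereocentre.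

Step 13
Reactants: 16 C3=C4 trimethylsilyl enol ether
Product: 18 C3 enol triflate (C3(OTf)=C4), via lithium enolate 17 (not isolated)
Conditions: MeLi, THF, 0 °C; then PhNTf2, THF/DMPU, 0 °C → rt
Reagents that add atoms: N-phenylbis(trifluoromethanesulfonimide), O=S(=O)(N(c1ccccc1)S(=O)(=O)C(F)(F)F)C(F)(F)F
Why: Si–O cleavage by methyllithium releases the tetrasubstituted enolate without moving the double bond, and O-sulfonylation fixes it as the enol triflate.

Step 14
Reactants: 18 C3 enol triflate
Product: 19 Δ3 alkene silyl ether (C3=C4, 4-Me; 8α-CH2OSi(i-Pr)3)
Conditions: Pd(OAc)2 (5 mol %), PPh3, Bu3N, HCO2H, DMF, 60 °C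
Reagents that add atoms: none
Why: Oxidative addition of zerovalent palladium into the vinyl C–O bond, formate exchange, loss of CO2 and C–H reductive elimination replace the triflate by hydrogen with the alkene held at C3=C4 (palladium-catalysed formate reduction of an enol triflate).

Step 15
Reactants: 19 Δ3 alkene silyl ether
Product: 20 C11 alcohol
Conditions: Bu4NF, THF, 50 °C
Reagents that add atoms: none
Why: Fluoride cleaves the Si–O bond; nothing else in the molecule responds to fluoride.

Step 16
Reactants: 20 C11 alcohol
Product: 21 C11 aldehyde
Conditions: DMP, NaHCO3, CH2Cl2, rt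
Reagents that add atoms: none
Why: Hypervalent iodine oxidation of the neopentylic primary alcohol stops at the aldehyde, which has no α-hydrogen; the buffer keeps the C3=C4 alkene from acid-induced migration.

Step 17
Reactants: 21 C11 aldehyde, 22 1,2,4,5-tetramethoxybenzene
Product: 24 C11 benzylic alcohol (2,3,5,6-tetramethoxyphenyl carbinol, both C11 epimers), via 2,3,5,6-tetramethoxyphenyllithium 23 (not isolated)
Conditions: 22, n-BuLi, TMEDA, THF, 0 °C → rt; then 21, −78 → 0 °C
Reagents that add atoms: none
Why: Lithiation between two methoxy groups (directed ortho-metalation) and 1,2-addition of the aryllithium to the non-enolisable aldehyde; the new carbinol centre is formed as a mixture and is removed in step 18.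

Step 18
Reactants: 24 C11 benzylic alcohol
Product: 25 3-(decalinylmethyl)-1,2,4,5-tetramethoxybenzene
Conditions: Li, NH3(l)/THF, −78 °C; then NH4Cl
Reagents that add atoms: none
Why: Electron transfer to the arene, loss of the benzylic oxygen and protonation of the benzylic anion (dissolving-metal hydrogenolysis of a benzylic alcohol); the isolated trisubstituted alkene is inert and the electron-rich ring is not reduced without an added alcohol.

Step 19
Reactants: 25 tetramethoxyarene
Product: 26 2,5-dimethoxy-3-(decalinylmethyl)-1,4-benzoquinone
Conditions: (NH4)2Ce(NO3)6, MeCN/H2O, 0 °C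
Reagents that add atoms: water, O
Why: One-electron oxidation by tetravalent cerium, attack of water at methoxy-bearing carbons and loss of two methanol give the p-quinone (oxidative demethylation); either para pair of methoxy groups leads to the same quinone.

Step 20
Reactants: 26 dimethoxyquinone
Product: 27 2-hydroxy-5-methoxy-3-(decalinylmethyl)-1,4-benzoquinone
Conditions: KOH, MeOH/H2O, rt; then 1 M HCl
Reagents that add atoms: potassium hydroxide, [K+].[OH-]
Why: Addition–elimination of hydroxide on the vinylogous ester; the methoxy group next to the alkyl chain is twisted out of conjugation and is the one displaced, and the resulting vinylogous carboxylate protects the second methoxy group.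

Step 21
Reactants: 27 hydroxyquinone
Product: 29 ring-contracted dihydroxy acid (C1′: OH, CO2H; C5′: OH, CH2-decalin; C4′=O; C2′=C3′–OMe), via 3-hydroxy-1,2,4-trione 28 (not isolated)
Conditions: 30% H2O2, Na2CO3, dioxane/H2O, rt → 50 °C; then Na2SO3, 1 M HCl to pH 3
Reagents that add atoms: hydrogen peroxide, OO; water, O
Why: Alkaline peroxide hydroxylates the enolic carbon C3 and removes the one hydrogen that would let the trione fall back to the hydroxyquinone; hydroxide then adds to the 1,2-dione and a 1,2-shift contracts the ring to the α-hydroxy acid (first stage of the Hooker oxidation, a benzilic acid rearrangement); C1′ and the temporary C5′ carbinol form without control.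

Step 22
Reactants: 29 dihydroxy acid
Product: 30 dihydroxy methyl ester
Conditions: Me3SiCHN2, MeOH/PhMe, 0 °C
Reagents that add atoms: (trimethylsilyl)diazomethane, C[Si](C)(C)C=[N+]=[N-]
Why: The acid protonates the diazo compound and the carboxylate is methylated; tertiary alcohols and the enone are untouched.

Step 23
Reactants: 30 dihydroxy methyl ester
Product: 31 dysidenone A
Conditions: SmI2 (2.5 equiv), THF/MeOH, −78 °C; HPLC separation
Reagents that add atoms: none
Why: Two-electron reduction of the C4′ ketone expels the α-hydroxyl and gives a samarium enolate that is protonated to C5′–H (reductive cleavage of an α-hydroxy ketone); the diastereomer with C11 trans to the C1′ hydroxyl in the required C1′ series is isolated by chromatography, and isomers that differ only at C5′ can be re-equilibrated through the enol and recycled.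

## Compound list

1 | pent-1-en-3-one | CCC(=O)C=C | starting material
2 | (Z)-3-(triisopropylsilyloxy)penta-1,3-diene | C=C/C(O[Si](C(C)C)(C(C)C)C(C)C)=C/C | intermediate
3 | 2,5-dimethyl-1,4-benzoquinone | CC1=CC(=O)C(C)=CC1=O | starting material
4 | cis-fused adduct (C2=C3 silyl enol ether, 4β-Me, 5α-Me, 10α-H, 7-ene-6,9-dione) | CC1=CC(=O)[C@]2(C)[C@H](C)C(O[Si](C(C)C)(C(C)C)C(C)C)=CC[C@@H]2C1=O | intermediate
5 | trans-fused ene-dione (10β-H) | CC1=CC(=O)[C@]2(C)[C@H](C)C(O[Si](C(C)C)(C(C)C)C(C)C)=CC[C@H]2C1=O | intermediate
6 | 9-methylene dienone | CC1=CC(=O)[C@]2(C)[C@H](C)C(O[Si](C(C)C)(C(C)C)C(C)C)=CC[C@H]2C1=C | intermediate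
7 | 9α-methyl enone | CC1=CC(=O)[C@]2(C)[C@H](C)C(O[Si](C(C)C)(C(C)C)C(C)C)=CC[C@H]2[C@H]1C | intermediate
8 | C3 dioxolane enone | CC1=CC(=O)[C@]2(C)[C@H](C)C3(OCCO3)CC[C@H]2[C@H]1C | intermediate
9 | trimethylsilyl dienol ether (C6(OSiMe3)=C7, C8=C11H2) | C=C1C=C(O[Si](C)(C)C)[C@]2(C)[C@H](C)C3(OCCO3)CC[C@H]2[C@H]1C | intermediate (not isolated)
10 | 11-hydroxy enone | OCC1=CC(=O)[C@]2(C)[C@H](C)C3(OCCO3)CC[C@H]2[C@H]1C | intermediate
11 | 11-triisopropylsilyloxy enone | CC(C)[Si](C(C)C)(C(C)C)OCC1=CC(=O)[C@]2(C)[C@H](C)C3(OCCO3)CC[C@H]2[C@H]1C | intermediate
12 | lithium C6 enolate (8β-Me, 8α-CH2OSi) | CC(C)[Si](C(C)C)(C(C)C)OC[C@@]1(C)C=C(O[Li])[C@]2(C)[C@H](C)C3(OCCO3)CC[C@H]2[C@H]1C | intermediate (not isolated)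
13 | C6 enol triflate | CC(C)[Si](C(C)C)(C(C)C)OC[C@@]1(C)C=C(OS(=O)(=O)C(F)(F)F)[C@]2(C)[C@H](C)C3(OCCO3)CC[C@H]2[C@H]1C | intermediate
14 | saturated ketal silyl ether | CC(C)[Si](C(C)C)(C(C)C)OC[C@@]1(C)CC[C@]2(C)[C@H](C)C3(OCCO3)CC[C@H]2[C@H]1C | intermediate
15 | C3 ketone | CC(C)[Si](C(C)C)(C(C)C)OC[C@@]1(C)CC[C@]2(C)[C@H](C)C(=O)CC[C@H]2[C@H]1C | intermediate
16 | C3=C4 trimethylsilyl enol ether | CC(C)[Si](C(C)C)(C(C)C)OC[C@@]1(C)CC[C@]2(C)C(C)=C(O[Si](C)(C)C)CC[C@H]2[C@H]1C | intermediate
17 | lithium C3=C4 enolate | CC(C)[Si](C(C)C)(C(C)C)OC[C@@]1(C)CC[C@]2(C)C(C)=C(O[Li])CC[C@H]2[C@H]1C | intermediate (not isolated)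
18 | C3 enol triflate | CC(C)[Si](C(C)C)(C(C)C)OC[C@@]1(C)CC[C@]2(C)C(C)=C(OS(=O)(=O)C(F)(F)F)CC[C@H]2[C@H]1C | intermediate
19 | Δ3 alkene silyl ether | CC(C)[Si](C(C)C)(C(C)C)OC[C@@]1(C)CC[C@]2(C)C(C)=CCC[C@H]2[C@H]1C | intermediate
20 | C11 alcohol | OC[C@@]1(C)CC[C@]2(C)C(C)=CCC[C@H]2[C@H]1C | intermediate
21 | C11 aldehyde | O=C[C@@]1(C)CC[C@]2(C)C(C)=CCC[C@H]2[C@H]1C | intermediate
22 | 1,2,4,5-tetramethoxybenzene | COc1cc(OC)c(OC)cc1OC | starting material
23 | 2,3,5,6-tetramethoxyphenyllithium | [Li]c1c(OC)c(OC)cc(OC)c1OC | intermediate (not isolated)
24 | C11 benzylic alcohol (C11 epimers) | OC(c1c(OC)c(OC)cc(OC)c1OC)[C@@]1(C)CC[C@]2(C)C(C)=CCC[C@H]2[C@H]1C | intermediate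
25 | 3-(decalinylmethyl)-1,2,4,5-tetramethoxybenzene | COc1cc(OC)c(OC)c(C[C@@]2(C)CC[C@]3(C)C(C)=CCC[C@H]3[C@H]2C)c1OC | intermediate
26 | 2,5-dimethoxy-3-(decalinylmethyl)-1,4-benzoquinone | COC1=CC(=O)C(OC)=C(C[C@@]2(C)CC[C@]3(C)C(C)=CCC[C@H]3[C@H]2C)C1=O | intermediate
27 | 2-hydroxy-5-methoxy-3-(decalinylmethyl)-1,4-benzoquinone | COC1=CC(=O)C(O)=C(C[C@@]2(C)CC[C@]3(C)C(C)=CCC[C@H]3[C@H]2C)C1=O | intermediate
28 | 3-hydroxy-3-(decalinylmethyl)-5-methoxycyclohex-5-ene-1,2,4-trione (C3 epimers) | COC1=CC(=O)C(=O)C(O)(C[C@@]2(C)CC[C@]3(C)C(C)=CCC[C@H]3[C@H]2C)C1=O | intermediate (not isolated)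
29 | ring-contracted 1′,5′-dihydroxy acid (C1′/C5′ isomers) | COC1=CC(O)(C(=O)O)C(O)(C[C@@]2(C)CC[C@]3(C)C(C)=CCC[C@H]3[C@H]2C)C1=O | intermediate
30 | 1′,5′-dihydroxy methyl ester (C1′/C5′ isomers) | COC(=O)C1(O)C=C(OC)C(=O)C1(O)C[C@@]2(C)CC[C@]3(C)C(C)=CCC[C@H]3[C@H]2C | intermediate
31 | dysidenone A | COC(=O)[C@]1(O)C=C(OC)C(=O)[C@@H]1C[C@@]1(C)CC[C@]2(C)C(C)=CCC[C@H]2[C@H]1C | target

## Step count and least certain steps

Total: 23 steps. Longest linear sequence: 23 steps (1 to 31); 3 and 22 are commercial and enter in steps 2 and 17.

**Step 2 (key step).** The methyl on the bond-forming diene terminus crowds the catalyst-bound quinone as the C4–C5 bond forms next to a quaternary centre, so facial selectivity may erode or the diene may add in the reverse orientation. The strong acid co-catalyst may also hydrolyse or oligomerise the diene before it reacts. Fallback, from 2 and 3 back to 5: the cycloaddition is run without chiral control (BF3·OEt2, CH2Cl2, −78 °C), which gives 4 together with its mirror image, the ent-adduct F1. DBU then gives 5 together with the ent-trans ene-dione F2, and the two are separated by preparative chromatography on a chiral stationary phase; the route continues from 5.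

**Step 4.** Methylenation may fail to discriminate between the two conjugated carbonyls, or may go twice, if the C4 and C5 methyls screen C6 less well than expected. Fallback, from 5 back to 8: the conjugation is removed first so that C6 is a plain neopentyl ketone. Zn/NH4Cl in aqueous EtOH reduces the ene-dione to the saturated 6,9-dione F3. Wittig methylenation (Ph3P=CH2, THF) then takes the unhindered C9 ketone to give the methylene ketone F4. Hydrogenation with H2 and RhCl(PPh3)3 gives the 9α-methyl ketone F5, and ethylene glycol/TsOH converts the enol ether to the dioxolane ketone F6. IBX in DMSO at 70 °C dehydrogenates the only enolisable side of C6 and gives 8.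

**Step 7.** Deprotonation may occur at C9 and not at the methyl, which would scramble C9 and give an endocyclic dienol ether, or oxygen may be transferred to C7 and not to C11. Fallback, from 8 back to 10: a radical route replaces the anionic one. NBS with AIBN in PhCF3 at reflux brominates the allylic methyl to the bromide F7 (Wohl–Ziegler). KOAc in DMF gives the acetate F8, and K2CO3 in MeOH releases 10.

**Step 9.** Conjugate addition may stall at the fully substituted β-carbon beside the axial C9 methyl, leaving electron-transfer reduction of the enone as the main pathway. Fallback, from 11 back to 13: the methyl is brought in as a methylene. Dimethylsulfoxonium methylide (Me3S(O)I, NaH, DMSO) adds to the β face to give the cyclopropyl ketone F9 (Corey–Chaykovsky cyclopropanation). Li in NH3/THF cleaves the exocyclic cyclopropane bond that overlaps with the carbonyl to give the C8 methyl and the C6 enolate, which is trapped with PhNTf2 as 13.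

**Step 12.** Equilibration may stop short, leaving the C2=C3 enol ether and hence the wrong alkene, because the C4 hydrogen of the cycloaddition-derived epimer is equatorial and slow to exchange. Fallback, from 15 back to 19: the kinetic position is used on purpose. LiN(i-Pr)2 then PhNTf2 gives the kinetic C2=C3 triflate F10, and the formate reduction of step 14 gives the Δ2 alkene F11. RhCl3·3H2O in EtOH at 80 °C moves the double bond to the trisubstituted C3=C4 position, giving 19.

**Step 21.** The peroxide may go on to cleave the contracted ring (nucleophilic epoxidation of the new enone or retro-Claisen opening of the trione), because unlike a naphthoquinone this substrate has no benzo ring to stop further oxidation. Fallback, from 27 back to 30: hydroxylation and contraction are separated and the oxidant is changed to an electrophilic one. KN(SiMe3)2 and 2-(phenylsulfonyl)-3-phenyloxaziridine in THF at −78 °C hydroxylate the enolate carbon, and the hydroxy trione 28 is isolated. NaOMe in dry MeOH then effects the benzilic ester rearrangement straight to 30, with no free acid and no peroxide present.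

## Further compounds

F1 | step 2 | ent-adduct (mirror image of 4) | CC1=CC(=O)[C@@]2(C)[C@@H](C)C(O[Si](C(C)C)(C(C)C)C(C)C)=CC[C@H]2C1=O
F2 | step 2 | ent-trans ene-dione (mirror image of 5) | CC1=CC(=O)[C@@]2(C)[C@@H](C)C(O[Si](C(C)C)(C(C)C)C(C)C)=CC[C@@H]2C1=O
F3 | step 4 | saturated 6,9-dione (C8 epimers) | CC1CC(=O)[C@]2(C)[C@H](C)C(O[Si](C(C)C)(C(C)C)C(C)C)=CC[C@H]2C1=O
F4 | step 4 | 9-methylene ketone (C8 epimers) | CC1CC(=O)[C@]2(C)[C@H](C)C(O[Si](C(C)C)(C(C)C)C(C)C)=CC[C@H]2C1=C
F5 | step 4 | 9α-methyl ketone (C8 epimers) | CC1CC(=O)[C@]2(C)[C@H](C)C(O[Si](C(C)C)(C(C)C)C(C)C)=CC[C@H]2[C@H]1C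
F6 | step 4 | dioxolane ketone (C8 epimers) | CC1CC(=O)[C@]2(C)[C@H](C)C3(OCCO3)CC[C@H]2[C@H]1C
F7 | step 7 | 11-bromo enone | BrCC1=CC(=O)[C@]2(C)[C@H](C)C3(OCCO3)CC[C@H]2[C@H]1C
F8 | step 7 | 11-acetoxy enone | CC(=O)OCC1=CC(=O)[C@]2(C)[C@H](C)C3(OCCO3)CC[C@H]2[C@H]1C
F9 | step 9 | 7β,8β-methano cyclopropyl ketone | CC(C)[Si](C(C)C)(C(C)C)OC[C@]12C[C@@H]2C(=O)[C@]3(C)[C@H](C)C4(OCCO4)CC[C@H]3[C@H]1C
F10 | step 12 | kinetic C2=C3 enol triflate | CC(C)[Si](C(C)C)(C(C)C)OC[C@@]1(C)CC[C@]2(C)[C@H](C)C(OS(=O)(=O)C(F)(F)F)=CC[C@H]2[C@H]1C
F11 | step 12 | Δ2 alkene silyl ether | CC(C)[Si](C(C)C)(C(C)C)OC[C@@]1(C)CC[C@]2(C)[C@H](C)C=CC[C@H]2[C@H]1C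
F0 | step 21 | none | none
A1 | alternative 1 | cross-conjugated dienone for the 4π-electrocyclisation | COC(=O)/C=C(\C[C@@]1(C)CC[C@]2(C)C(C)=CCC[C@H]2[C@H]1C)C(=O)C(=C)OC
A2 | alternative 1 | 1′-deoxy cyclopentenone ester | COC(=O)[C@H]1C=C(OC)C(=O)[C@@H]1C[C@@]1(C)CC[C@]2(C)C(C)=CCC[C@H]2[C@H]1C
A3 | alternative 2 | acyclic trienone | C=CC(=O)C(C)(C)CC/C(C)=C(\C)C=C
A4 | alternative 2 | trans-decalone with gem-dimethyl C8 | CC1(C)CC[C@]2(C)C(C)=CCC[C@H]2C1=O
A5 | alternative 3 | (bromomethyl)dimethylsilyl ether with C9=C10 alkene | BrC[Si](C)(C)OC[C@@]1(C)CC[C@]2(C)C3(OCCO3)CCCC2=C1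
A6 | alternative 3 | trans-decalin with cis-fused siloxane | C[Si]1(C)OC[C@@]2(C)CC[C@]3(C)C4(OCCO4)CCC[C@H]3[C@H]2C1
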